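(The readings are calculated with constants of no real substance, noise included.)

**What stands.** Friday's and Sunday's runs, averaged, held more substrate than intermediate A when the feed stopped: 34.7% against 27.3% at 2.00 min. Their charges differ, yet their substrate and intermediate A readings up to 4.00 min agree within the scatter, so we carry those to your flask, whose charge lies between.

| flask | substrate | capture agent | remark | time |
|---|---|---|---|---|
| Friday's | 6.7 × 10⁻⁴ M (fed, over 2.0 min) | 0.050 mM | run made earlier |  |
| Sunday's | 0.0015 M (fed, over 2.0 min) | 0.050 mM | run made earlier |  |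
| Saturday's | 0.0010 M (fed, over 2.0 min) | 0.075 mM | run made earlier |  |
| flask | 0.0010 M (fed, over 2.0 min) | 0.0500 mM |  | 80 min |

- Friday's (time / min: intermediate A / %, product / %, substrate / %): 1.00: 14.3, 0.4, 26.4; 2.00: 28.2, 15.6, 35.3; 4.00: 7.3, 65.6, 2.4; 10.0: 0.9, 91.5, 0; 20.0: 0, 91.6, 0.4; 40.0: 0, 89.0, 1.5; 90.0: 0, 89.7, 0.8
- Sunday's (time / min: intermediate A / %, product / %, substrate / %): 1.00: 14.1, 1.3, 26.3; 2.00: 26.5, 15.5, 34.1; 4.00: 6.4, 66.6, 3.0; 10.0: 0, 94.0, 1.1; 20.0: 0, 92.5, 1.4; 40.0: 0, 92.6, 1.1; 90.0: 0, 92.8, 0
- Saturday's (time / min: intermediate A / %, product / %, substrate / %): 1.00: 13.6, 2.1, 27.3; 3.00: 17.8, 43.1, 10.6; 10.0: 0, 91.3, 2.2; 30.0: 0, 89.9, 0; 90.0: 0.3, 87.9, 1.2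

(scatter of a reading: 1 percentage point)

- the numbers in the tables scatter by 1 percentage point (one standard deviation)
- percentages count the whole charge, also what has not yet gone in

- when, up to 80 min, the flask holds most intermediate A
- the amount of intermediate A, in percent of the substrate charged, at that time

**Our ratio.** In the minute before that, those two runs lost 41.7% of the charge from substrate, while intermediate A rose 13.1%. Against mean amounts of 30.5% and 20.8%, that means 1.36 min⁻¹ for substrate and 1.37 min⁻¹ for intermediate A. Dividing one by the other removes time and gives the hand-over ratio, the amount of intermediate A per amount of substrate at which intermediate A gains as fast as it loses: 0.995.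

**When you come.** Your flask stops feeding at 2.0 min; from those runs we expect a ratio of 0.787 there, lower than that, so we expect intermediate A still to climb. We reckon the ratio is met at 2.13 min, holding 28.0%.

**Don't touch.** Leave the capture agent as charged: Saturday's run, with 0.075 mM, read 13.6% at 1.00 min, beside Friday's 14.3%.

The forecast says 28.5% at 2.15 min, on the ground that “neither concentration matters”.

**The flask.** It tops at 27.8% at 2.14 min.

    substrate → intermediate A (k = 0.0220 s⁻¹)
    intermediate A → intermediate B (k = 0.0230 s⁻¹)
    intermediate B ⇌ product (K = 30.0, k = 0.0180 s⁻¹)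
    intermediate B + capture agent → trapped intermediate (k = 30.0 L mol⁻¹ s⁻¹)

By 2.68 min the flask is down to 23.3%. At its top it holds a ratio of 0.957, beside our 0.995. Saturday's run at 3.00 min read 1.68, higher than the hand-over ratio, so it was past its top, with 17.8% of intermediate A.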